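The slowness in the theta run sat in a long tail. Theta had 14% of double product after 10.0 min but still 52% after 120 min, while its first product read 2% or less.

| setting | theta | gamma | grey | violet | amber |
|---|---|---|---|---|---|
| substrate | 0.10 M | 0.10 M | 0.10 M | 0.10 M | 0.10 M |
| reagent | 0.16 M | 0.36 M | 0.200 M | 0.250 M | 0.300 M |
| remark | run made earlier | run made earlier |  |  |  |
| time |  |  | 4.0 h | 4.0 h | 4.0 h |

| run | time / min | double product / % | first product / % |
|---|---|---|---|
| theta | 10.0 | 14 | 0 |
| theta | 20.0 | 25 | 0 |
| theta | 50.0 | 40 | 2 |
| theta | 120 | 52 | 1 |
| gamma | 30.0 | 88 | 0 |
| gamma | 60.0 | 95 | 2 |
| gamma | 90.0 | 100 | 0 |
| gamma | 120 | 99 | 1 |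

(readings scatter by 1.5 percentage points)

* how much double product is there at the end, in percent of the substrate charged: for each flask in turn (grey, violet, amber)

- on the list of suspects stand: substrate + reagent <-> first product; substrate + reagent -> other mono adduct; reagent + first product -> double product; reagent + other mono adduct -> double product; reagent <-> dormant form

I took the substrate to be gone within minutes into the other mono adduct, which nobody read, so that I was watching a second addition (the rate-limiting step). As fractions of the substrate charge, the adduct remaining is what double product has not yet taken. The leftover reagent, dormant form counted in, is the reagent charge less one per substrate and one per double product. The theta reading of 40% at 50.0 min then gives, with that reading's scatter, 0.0294 /min for the finishing rate, the gain of double product per unit time divided by remaining adduct and leftover reagent.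

I turned the question round: what would grey need in order to finish? Grey holds 2.00 reagents per substrate, just what double product takes, so both leftovers stay equal and the remainder is one over one plus finishing rate times time. Leaving a hundredth needs that product near 100, and grey stands at 7.05, so I expected 87.6%. Violet has a surplus of 0.500 reagents per substrate and amber 1.00, so their remainders fall exponentially, and I reckoned 99.0% and >99.9%.

The forecast, holding that “the rate rises steeply with reagent”, gave 74%, 90% and 98%, lower than mine in grey. The flasks gave 88.2%, 99.2% and 100%.

    substrate + reagent ⇌ first product (K = 4.16 /M, k = 0.567 /M/s)
    substrate + reagent → other mono adduct (k = 0.177 /M/s)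
    reagent + first product → double product (k = 0.0175 /M/s)
    reagent + other mono adduct → double product (k = 0.0139 /M/s)
    reagent ⇌ dormant form (K = 1.64, k = 0.00727 /s)

Two things acting together are part of what stands behind violet's 99.2%: reagent adding to the other mono adduct, and dormant form returning to reagent. The violet run gives 4.85% without the first and 18.3% without the second. At 2.00 h the finishing rate puts the other mono adduct at 22.1% in grey and 6.45% in violet, and the flasks held 21.2% and 5.65%.

The earlier runs and the new flask were computed for substances that don't exist, and the scatter is random.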